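Ring B (C5–C10) of the trans-decalin C1–C10 holds quaternary C10 between C5 and C9. With oxygen on C8 and a C6=C7 alkene it is a cyclohexene retron, and its diene (C5–C8) and dienophile (C9=C10) are already tied by the ring A carbons C1–C4.
Retrosynthesis: undo the C7 hydroxylation and the acetate pattern, then cut C8=C17 (Wittig), C12–C13 (B-alkyl Suzuki–Miyaura) and C11=C12 (Wittig). C5–C10 and C8–C9 are then cut together, giving an acyclic (E,E,E)-trienoyl oxazolidinone.
The triene is cut at C6=C7 and C5=C6 (two Wittig homologations) and at C4–C19 (1,2-shift in an epoxy silyl ether). Its C5–C4–C3–C2–C1–C10–C9 chain is hepta-1,6-diyne.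
Forward: the chain is built first (both trisubstituted alkenes by carboalumination), rings A and B close together in one cycloaddition, and then come the side chain, exocyclic methylene, C7–OH and C19 acetate.
Stereochemistry: C4 comes from asymmetric epoxidation plus a stereospecific migration, and C9 and C10 from (S)-4-benzyloxazolidinone. C5 and C8 follow from the endo transition state and the alkene geometries, C7 from axial oxygen delivery by SeO2, and C13=C14 from an (E)-vinyl iodide.

Key step: step 12

Remark: labdane numbering is used for every intermediate. The 1,2-shift of step 5 is taken to occur with inversion at the migration terminus, as is general for epoxy silyl ethers of 3,3-disubstituted allylic alcohols.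

Step 1
Reactants: 1 hepta-1,6-diyne
Product: 3 diethyl (2E,7E)-3,7-dimethylnona-2,7-dienedioate, via bis(alkenyl)alane 2 (not isolated)
Conditions: Me3Al (4 equiv), Cp2ZrCl2 (0.4 equiv), ClCH2CH2Cl, 0 °C to rt; then ClCO2Et, 0 °C to rt
Reagents that add atoms: trimethylaluminium, C[Al](C)C; ethyl chloroformate, CCOC(=O)Cl
Why: Twofold Negishi carboalumination adds Me–Al syn to each alkyne with aluminium at the terminus, and acylation of the alkenyl–aluminium bonds with retention gives both (E)-trisubstituted enoates (methyls C18 and C20, carbonyl carbons C19 and C11) in one operation.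

Step 2
Reactants: 3 diethyl (2E,7E)-3,7-dimethylnona-2,7-dienedioate
Product: 4 ethyl (2E,7E)-9-hydroxy-3,7-dimethylnona-2,7-dienoate
Conditions: i-Bu2AlH (2.0 equiv), CH2Cl2, −78 °C; aq. potassium sodium tartrate
Reagents that add atoms: none
Why: 1,2-Reduction of one enoate to the allylic alcohol with i-Bu2AlH is statistical because the two ends are equivalent, but diester, hydroxy ester and diol differ strongly in polarity and recovered 3 can be recycled.

Step 3
Reactants: 4 ethyl (2E,7E)-9-hydroxy-3,7-dimethylnona-2,7-dienoate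
Product: 5 ethyl (2E)-6-[(2R,3R)-3-(hydroxymethyl)-2-methyloxiran-2-yl]-3-methylhex-2-enoate
Conditions: Ti(OiPr)4 (10 mol %), D-(−)-diethyl tartrate (12 mol %), t-BuOOH, 4 Å MS, CH2Cl2, −20 °C
Reagents that add atoms: tert-butyl hydroperoxide, CC(C)(C)OO
Why: Sharpless asymmetric epoxidation is directed by the allylic hydroxyl, so the electron-poor enoate alkene stays untouched, and the D-(−)-tartrate ligand gives the (2R,3R)-epoxide of an (E)-3,3-disubstituted allylic alcohol, the mirror image of the sense known for L-(+)-tartrate with geraniol-type substrates.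

Step 4
Reactants: 5 ethyl (2E)-6-[(2R,3R)-3-(hydroxymethyl)-2-methyloxiran-2-yl]-3-methylhex-2-enoate
Product: 6 TBS ether of 5
Conditions: TBSCl, imidazole, DMF, 0 °C to rt
Reagents that add atoms: tert-butyldimethylsilyl chloride, CC(C)(C)[Si](C)(C)Cl
Why: Routine silylation of the primary alcohol installs the bulky silyl ether that steers the aluminium reagent of the next step to the epoxide oxygen and gives the siloxymethyl group its migratory aptitude.

Step 5
Reactants: 6 TBS ether of 5
Product: 7 ethyl (2E,7R)-8-(tert-butyldimethylsilyloxy)-7-formyl-3,7-dimethyloct-2-enoate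
Conditions: MeAl(OAr)2 (2.2 equiv; Ar = 4-bromo-2,6-di-tert-butylphenyl, from Me3Al + 2 ArOH), CH2Cl2, −78 to −40 °C
Reagents that add atoms: none
Why: In this semipinacol-type rearrangement of an epoxy silyl ether to a β-siloxy aldehyde, the bulky aluminium aryloxide ionises the epoxide at its tertiary carbon while the siloxymethyl group migrates anti to the departing oxygen, so the epoxide configuration passes with inversion to quaternary C4 (bearing C5 as CHO, C19 as CH2OTBS, C18 and C3), and the second equivalent of reagent covers coordination to the ester.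

Step 6
Reactants: 7 ethyl (2E,7R)-8-(tert-butyldimethylsilyloxy)-7-formyl-3,7-dimethyloct-2-enoate
Product: 8 ethyl (2E,7S)-7-[(tert-butyldimethylsilyloxy)methyl]-9-methoxy-3,7-dimethylnona-2,8-dienoate (E/Z mixture at the enol ether)
Conditions: MeOCH2PPh3Cl, KN(SiMe3)2, THF, −78 to 0 °C
Reagents that add atoms: (methoxymethyl)triphenylphosphonium chloride, COC[P+](c1ccccc1)(c1ccccc1)c1ccccc1.[Cl-]
Why: Wittig methoxymethylenation of the non-enolisable neopentyl aldehyde adds C6 at the aldehyde oxidation level, the aldehyde outruns the conjugated ester toward the ylide, and the enol ether geometry is irrelevant because both isomers later hydrolyse to one aldehyde.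

Step 7
Reactants: 8 enol ether ester
Product: 9 (2E,7S)-7-[(tert-butyldimethylsilyloxy)methyl]-9-methoxy-3,7-dimethylnona-2,8-dienoic acid
Conditions: LiOH, THF–MeOH–H2O, 45 °C; then dilute HCl to pH 4, 0 °C
Reagents that add atoms: lithium hydroxide, [Li+].[OH-]
Why: Saponification is carried out while the future aldehyde is masked as a base-stable enol ether, and the neopentyl TBS ether survives hydroxide.

Step 8
Reactants: 9 enol ether acid; 10 (S)-4-benzyl-1,3-oxazolidin-2-one
Product: 12 (S)-4-benzyl-3-[(2E,7S)-7-[(tert-butyldimethylsilyloxy)methyl]-9-methoxy-3,7-dimethylnona-2,8-dienoyl]oxazolidin-2-one, via mixed pivalic anhydride 11 (not isolated)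
Conditions: t-BuCOCl, Et3N, THF, −20 °C; then LiCl, 10, −20 °C to rt
Reagents that add atoms: pivaloyl chloride, CC(C)(C)C(=O)Cl (the pivaloyl group stays only in 11)
Why: Mixed-anhydride N-acylation under LiCl/Et3N activation is mild enough not to deconjugate the β,β-disubstituted enoyl unit or touch the enol ether, and it turns any minor C4 enantiomer into a separable diastereomer.

Step 9
Reactants: 12 enol ether imide
Product: 13 (S)-4-benzyl-3-[(2E,7S)-7-[(tert-butyldimethylsilyloxy)methyl]-3,7-dimethyl-9-oxonon-2-enoyl]oxazolidin-2-one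
Conditions: TsOH·H2O (10 mol %), acetone–H2O, rt
Reagents that add atoms: water, O
Why: Acid-catalysed enol ether hydrolysis unveils the C6 aldehyde under conditions that the imide and the hindered neopentyl silyl ether tolerate.

Step 10
Reactants: 13 C6 aldehyde imide; 14 (triphenylphosphoranylidene)acetaldehyde
Product: 15 (S)-4-benzyl-3-[(2E,7S,9E)-7-[(tert-butyldimethylsilyloxy)methyl]-3,7-dimethyl-11-oxoundeca-2,9-dienoyl]oxazolidin-2-one
Conditions: toluene, 80 °C
Reagents that add atoms: none
Why: The Wittig reaction of a stabilised ylide is (E)-selective and neutral, so it adds C7 and C8 as an enal that still has γ-hydrogens on C5 and leaves the imide alone.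

Step 11
Reactants: 15 enal imide
Product: 16 (S)-4-benzyl-3-[(2E,7S,8E,10E)-11-acetoxy-7-[(tert-butyldimethylsilyloxy)methyl]-3,7-dimethylundeca-2,8,10-trienoyl]oxazolidin-2-one
Conditions: Ac2O, Et3N, DMAP (cat.), THF, rt to 40 °C
Reagents that add atoms: acetic anhydride, CC(=O)OC(C)=O
Why: Dienol acetylation of an enal (γ-deprotonation and O-acylation) proceeds from the s-trans enal to give the (E)-enol acetate, the quaternary C4 forces the new C5=C6 bond to be (E), and any (Z)-enol acetate is separable and inert in the next step.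

Step 12
Reactants: 16 (E,E,E)-trienoyl oxazolidinone with dienyl acetate terminus
Product: 17 trans-fused Diels–Alder adduct (6-ene; 8β-OAc; 9β-C11 imide; 10β-Me; 5α-H; 4β-axial CH2OTBS; 4α-Me)
Conditions: Me2AlCl (2.5 equiv), CH2Cl2, −30 to 0 °C
Reagents that add atoms: none
Why: Excess Me2AlCl turns the imide into a cationic bidentate aluminium chelate that locks the enoyl unit s-cis and lowers its LUMO, and the (1E,3E)-dienyl acetate adds to it in a concerted but asynchronous [4+2] in which C5–C10 runs ahead of C8–C9, the closest known reaction type being the dialkylaluminium chloride-promoted type 1 intramolecular Diels–Alder reaction of (2E,7E,9E)-deca-2,7,9-trienoyl oxazolidinones to trans-octalins. Ring B (C5–C10) is the six-membered cycloadduct ring, and ring A (C1–C5 plus C10) closes in the same event because the C1–C4 chain, folded as a chair, bridges diene terminus C5 and dienophile carbon C10. C9 and C10 are set by the benzyl group of the (S)-auxiliary, which blocks one face of the chelate so that the diene reaches the Cα-Si face, and their mutual relation (C11 cis to C20) is carried over from the (E)-alkene. C5 follows from the endo placement of the imide carbonyl combined with the (E)-C5=C6 bond (H5 anti to C20, hence trans fusion), and C8 from the (E)-enol acetate geometry (OAc cis to C11). The step needs endo over exo and one dienophile face over the other, both secured by chelation, and it needs a diene polarised to suit the tether-imposed pairing, which the acetoxy group provides by making C5 the most nucleophilic terminus for the electrophilic β-carbon C10. The resident centre C4 has little bias of its own because either folding places one of its two carbon substituents axial, so under auxiliary control C19 ends up axial and cis to C20.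

Step 13
Reactants: 17 Diels–Alder adduct
Product: 18 saturated adduct (8β-OAc; C11 imide; 19-OTBS)
Conditions: H2 (1 atm), PtO2 (cat.), EtOAc, rt
Reagents that add atoms: none
Why: Heterogeneous hydrogenation removes the only C=C bond from its open α face without creating a stereocentre, and platinum is preferred to palladium to suppress hydrogenolysis of the allylic acetate.

Step 14
Reactants: 18 saturated adduct
Product: 19 8β,11-diol (19-OTBS; 5α-H; 9α-H; 10β-Me)
Conditions: LiBH4 (excess), THF, 0 °C to rt
Reagents that add atoms: none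
Why: Borohydride reduction of the N-acyl oxazolidinone gives the C11 primary alcohol without touching C9, releases 10 for recovery and cleaves the acetate reductively in the same pot.

Step 15
Reactants: 19 8β,11-diol
Product: 20 8β-hydroxy-11-aldehyde (19-OTBS)
Conditions: TEMPO (cat.), PhI(OAc)2, CH2Cl2, rt
Reagents that add atoms: none
Why: Oxoammonium (TEMPO) oxidation is selective for primary over secondary alcohols, a preference reinforced here because the 8β-hydroxyl is axial and syn to C20, and the equatorial C9 substituent is already the thermodynamic one.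

Step 16
Reactants: 20 8β-hydroxy-11-aldehyde
Product: 21 8β-triethylsilyloxy-11-aldehyde (19-OTBS)
Conditions: TESOTf, 2,6-lutidine, CH2Cl2, −78 to 0 °C
Reagents that add atoms: triethylsilyl trifluoromethanesulfonate, CC[Si](CC)(CC)OS(=O)(=O)C(F)(F)F
Why: The reactive silyl triflate caps the hindered axial hydroxyl as is routine for aldol-type β-hydroxy aldehydes, which blocks retro-aldol opening in the basic olefination that follows.

Step 17
Reactants: 21 8β-triethylsilyloxy-11-aldehyde
Product: 22 C9 vinyl decalin (11-ene; 8β-OTES; 19-OTBS)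
Conditions: MePPh3Br, KN(SiMe3)2, THF, −78 °C to rt
Reagents that add atoms: methyltriphenylphosphonium bromide, C[P+](c1ccccc1)(c1ccccc1)c1ccccc1.[Br-]
Why: Wittig methylenation adds C12, since carbonyl addition of the unhindered ylide is faster than α-deprotonation of the β-silyloxy aldehyde.

Step 18
Reactants: 23 but-2-yn-1-ol
Product: 24 tert-butyl(but-2-yn-1-yloxy)diphenylsilane
Conditions: TBDPSCl, imidazole, CH2Cl2, rt
Reagents that add atoms: tert-butyldiphenylsilyl chloride, CC(C)(C)[Si](Cl)(c1ccccc1)c1ccccc1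
Why: Routine silylation gives an acid-stable ether at future C15 whose bulk also raises the regioselectivity of the next step.

Step 19
Reactants: 24 tert-butyl(but-2-yn-1-yloxy)diphenylsilane
Product: 26 (E)-tert-butyl[(3-iodobut-2-en-1-yl)oxy]diphenylsilane, via alkenylzirconocene 25 (not isolated)
Conditions: Cp2Zr(H)Cl (1.5 equiv), THF, rt to 40 °C; then I2, 0 °C
Reagents that add atoms: zirconocene chloride hydride Cp2Zr(H)Cl, [H][Zr](Cl)(C1C=CC=C1)C1C=CC=C1 (zirconium stays only in 25); iodine, II
Why: Hydrozirconation is a syn addition that, with excess reagent, equilibrates zirconium onto the alkyne carbon next to the smaller methyl group, and iodinolysis with retention gives the (E)-vinyl iodide.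

Step 20
Reactants: 22 C9 vinyl decalin; 26 (E)-vinyl iodide
Product: 28 17-norlabd-13E-ene (8β-OTES; 19-OTBS; 15-OTBDPS), via B-alkyl-9-BBN adduct 27 (not isolated)
Conditions: 9-BBN, THF, rt; then 26, Pd(dppf)Cl2 (5 mol %), AsPh3, Cs2CO3, DMF–H2O, rt
Reagents that add atoms: 9-borabicyclo[3.3.1]nonane, [H]B1C2CCCC1CCC2 (boron stays only in 27)
Why: 9-BBN adds anti-Markovnikov to the only alkene present, and B-alkyl Suzuki–Miyaura coupling with retention of the iodide geometry forms C12–C13 and fixes the (13E)-alkene.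

Step 21
Reactants: 28 17-norlabd-13E-ene tris-silyl ether
Product: 29 8β-alcohol (19-OTBS; 15-OTBDPS)
Conditions: PPTS (cat.), MeOH–CH2Cl2, rt
Reagents that add atoms: none
Why: Mild acid methanolysis removes the TES ether, which is far more labile than the neopentyl TBS and the acid-stable TBDPS ethers.

Step 22
Reactants: 29 8β-alcohol
Product: 30 17-norlabd-13E-en-8-one (19-OTBS; 15-OTBDPS)
Conditions: DMP (1,1,1-triacetoxy-1,1-dihydro-1,2-benziodoxol-3(1H)-one), CH2Cl2, rt
Reagents that add atoms: none
Why: Periodinane oxidation of the strained axial alcohol is fast and neutral, and leaves the alkene, the silyl ethers and C9 untouched.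

Step 23
Reactants: 30 8-ketone
Product: 31 labda-8(17),13E-diene (19-OTBS; 15-OTBDPS)
Conditions: MePPh3Br, KOt-Bu, THF, reflux
Reagents that add atoms: methyltriphenylphosphonium bromide, C[P+](c1ccccc1)(c1ccccc1)c1ccccc1.[Br-]
Why: Wittig methylenation of 8-oxo decalins of this kind is established, and enolisation does no harm because the C9 side chain is already equatorial.

Step 24
Reactants: 31 bis-silyl ether
Product: 32 labda-8(17),13E-diene-15,19-diol
Conditions: Bu4NF, THF, 50 °C
Reagents that add atoms: none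
Why: Fluoride cleaves both silyl ethers (gentle heating serves the neopentyl one) without affecting either alkene.

Step 25
Reactants: 32 15,19-diol
Product: 33 labda-8(17),13E-diene-15,19-diyl diacetate
Conditions: Ac2O, pyridine, DMAP (cat.), CH2Cl2, rt
Reagents that add atoms: acetic anhydride, CC(=O)OC(C)=O
Why: Exhaustive DMAP-catalysed acetylation installs the C19 acetate of the target and an electron-withdrawing ester at C15 that deactivates the C13 alkene for the next step.

Step 26
Reactants: 33 15,19-diacetate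
Product: 34 7α-hydroxylabda-8(17),13E-diene-15,19-diyl diacetate
Conditions: SeO2 (0.5 equiv), t-BuOOH, CH2Cl2, 0 °C to rt
Reagents that add atoms: tert-butyl hydroperoxide, CC(C)(C)OO (terminal oxygen source, relayed by SeO2, O=[Se]=O)
Why: In this SeO2 allylic oxidation selenium binds C17 in an ene step that removes the axial 7α-hydrogen and the [2,3]-shift returns oxygen to the same α face, which gives the axial 7α-alcohol at the ring CH2 rather than at the hindered C9 methine, while the alkene bearing the allylic acetate reacts more slowly, as in geranyl acetate.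

Step 27
Reactants: 34 7α-hydroxy 15,19-diacetate
Product: 35 19-acetoxylabda-8(17),13E-diene-7α,15-diol (target)
Conditions: K2CO3 (0.2 equiv), MeOH, 0 °C
Reagents that add atoms: none
Why: Base-catalysed transesterification discriminates on steric grounds, so the unhindered primary allylic acetate is methanolysed while the neopentyl, axial C19 acetate (syn to C20) is retained.

Compound list
1 | hepta-1,6-diyne | C#CCCCC#C | starting material
2 | (1E,6E)-2,6-dimethylhepta-1,6-diene-1,7-diylbis(dimethylalane) | C[Al](C)/C=C(\C)CCC/C(C)=C/[Al](C)C | intermediate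
3 | diethyl (2E,7E)-3,7-dimethylnona-2,7-dienedioate | CCOC(=O)/C=C(\C)CCC/C(C)=C/C(=O)OCC | intermediate
4 | ethyl (2E,7E)-9-hydroxy-3,7-dimethylnona-2,7-dienoate | CCOC(=O)/C=C(\C)CCC/C(C)=C/CO | intermediate
5 | ethyl (2E)-6-[(2R,3R)-3-(hydroxymethyl)-2-methyloxiran-2-yl]-3-methylhex-2-enoate | OC[C@H]1O[C@]1(C)CCC/C(C)=C/C(=O)OCC | intermediate
6 | TBS ether of 5 | CC(C)(C)[Si](C)(C)OC[C@H]1O[C@]1(C)CCC/C(C)=C/C(=O)OCC | intermediate
7 | ethyl (2E,7R)-8-(tert-butyldimethylsilyloxy)-7-formyl-3,7-dimethyloct-2-enoate | O=C[C@@](C)(CO[Si](C)(C)C(C)(C)C)CCC/C(C)=C/C(=O)OCC | intermediate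
8 | ethyl (2E,7S)-7-[(tert-butyldimethylsilyloxy)methyl]-9-methoxy-3,7-dimethylnona-2,8-dienoate (E/Z at the enol ether) | COC=C[C@@](C)(CO[Si](C)(C)C(C)(C)C)CCC/C(C)=C/C(=O)OCC | intermediate
9 | (2E,7S)-7-[(tert-butyldimethylsilyloxy)methyl]-9-methoxy-3,7-dimethylnona-2,8-dienoic acid | COC=C[C@@](C)(CO[Si](C)(C)C(C)(C)C)CCC/C(C)=C/C(=O)O | intermediate
10 | (S)-4-benzyl-1,3-oxazolidin-2-one | O=C1OC[C@H](Cc2ccccc2)N1 | starting material
11 | mixed pivalic anhydride of 9 | COC=C[C@@](C)(CO[Si](C)(C)C(C)(C)C)CCC/C(C)=C/C(=O)OC(=O)C(C)(C)C | intermediate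
12 | enol ether imide: N-acyl derivative of 10 with acid 9 | COC=C[C@@](C)(CO[Si](C)(C)C(C)(C)C)CCC/C(C)=C/C(=O)N1C(=O)OC[C@@H]1Cc1ccccc1 | intermediate
13 | C6 aldehyde imide, (2E,7S)-9-oxonon-2-enoyl oxazolidinone | O=CC[C@@](C)(CO[Si](C)(C)C(C)(C)C)CCC/C(C)=C/C(=O)N1C(=O)OC[C@@H]1Cc1ccccc1 | intermediate
14 | (triphenylphosphoranylidene)acetaldehyde | O=CC=P(c1ccccc1)(c1ccccc1)c1ccccc1 | starting material
15 | enal imide, (2E,7S,9E)-11-oxoundeca-2,9-dienoyl oxazolidinone | O=C/C=C/C[C@@](C)(CO[Si](C)(C)C(C)(C)C)CCC/C(C)=C/C(=O)N1C(=O)OC[C@@H]1Cc1ccccc1 | intermediate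
16 | (2E,7S,8E,10E)-11-acetoxyundeca-2,8,10-trienoyl oxazolidinone (cycloaddition precursor) | CC(=O)O/C=C/C=C/[C@@](C)(CO[Si](C)(C)C(C)(C)C)CCC/C(C)=C/C(=O)N1C(=O)OC[C@@H]1Cc1ccccc1 | intermediate
17 | trans-fused adduct, (1R,2S,4aR,5S,8aS)-octalin: 6-ene, 8β-OAc, 9β-C11 imide, 10β-Me, 5α-H, 4β-CH2OTBS | CC(=O)O[C@H]1C=C[C@H]2[C@@](C)(CO[Si](C)(C)C(C)(C)C)CCC[C@]2(C)[C@H]1C(=O)N1C(=O)OC[C@@H]1Cc1ccccc1 | intermediate
18 | 6,7-dihydro derivative of 17 | CC(=O)O[C@H]1CC[C@H]2[C@@](C)(CO[Si](C)(C)C(C)(C)C)CCC[C@]2(C)[C@H]1C(=O)N1C(=O)OC[C@@H]1Cc1ccccc1 | intermediate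
19 | 8β,11-diol, 19-OTBS trans-decalin | O[C@H]1CC[C@H]2[C@@](C)(CO[Si](C)(C)C(C)(C)C)CCC[C@]2(C)[C@H]1CO | intermediate
20 | 8β-hydroxy-11-aldehyde, 19-OTBS | O[C@H]1CC[C@H]2[C@@](C)(CO[Si](C)(C)C(C)(C)C)CCC[C@]2(C)[C@H]1C=O | intermediate
21 | 8β-triethylsilyloxy-11-aldehyde, 19-OTBS | CC[Si](CC)(CC)O[C@H]1CC[C@H]2[C@@](C)(CO[Si](C)(C)C(C)(C)C)CCC[C@]2(C)[C@H]1C=O | intermediate
22 | 9β-vinyl decalin, 8β-OTES, 19-OTBS | CC[Si](CC)(CC)O[C@H]1CC[C@H]2[C@@](C)(CO[Si](C)(C)C(C)(C)C)CCC[C@]2(C)[C@H]1C=C | intermediate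
23 | but-2-yn-1-ol | CC#CCO | starting material
24 | tert-butyl(but-2-yn-1-yloxy)diphenylsilane | CC#CCO[Si](c1ccccc1)(c1ccccc1)C(C)(C)C | intermediate
25 | (E)-alkenylzirconocene chloride from 24 | Cl[Zr](C1C=CC=C1)(C1C=CC=C1)/C(C)=C/CO[Si](c1ccccc1)(c1ccccc1)C(C)(C)C | intermediate
26 | (E)-tert-butyl[(3-iodobut-2-en-1-yl)oxy]diphenylsilane | C/C(I)=C\CO[Si](c1ccccc1)(c1ccccc1)C(C)(C)C | intermediate
27 | C12 B-alkyl-9-BBN adduct of 22 | CC[Si](CC)(CC)O[C@H]1CC[C@H]2[C@@](C)(CO[Si](C)(C)C(C)(C)C)CCC[C@]2(C)[C@H]1CCB1C2CCCC1CCC2 | intermediate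
28 | 17-norlabd-13E-ene, 8β-OTES, 19-OTBS, 15-OTBDPS | CC[Si](CC)(CC)O[C@H]1CC[C@H]2[C@@](C)(CO[Si](C)(C)C(C)(C)C)CCC[C@]2(C)[C@H]1CC/C(C)=C/CO[Si](c1ccccc1)(c1ccccc1)C(C)(C)C | intermediate
29 | 17-norlabd-13E-en-8β-ol, 19-OTBS, 15-OTBDPS | O[C@H]1CC[C@H]2[C@@](C)(CO[Si](C)(C)C(C)(C)C)CCC[C@]2(C)[C@H]1CC/C(C)=C/CO[Si](c1ccccc1)(c1ccccc1)C(C)(C)C | intermediate
30 | 17-norlabd-13E-en-8-one, 19-OTBS, 15-OTBDPS | O=C1CC[C@H]2[C@@](C)(CO[Si](C)(C)C(C)(C)C)CCC[C@]2(C)[C@H]1CC/C(C)=C/CO[Si](c1ccccc1)(c1ccccc1)C(C)(C)C | intermediate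
31 | labda-8(17),13E-diene, 19-OTBS, 15-OTBDPS | C=C1CC[C@H]2[C@@](C)(CO[Si](C)(C)C(C)(C)C)CCC[C@]2(C)[C@H]1CC/C(C)=C/CO[Si](c1ccccc1)(c1ccccc1)C(C)(C)C | intermediate
32 | labda-8(17),13E-diene-15,19-diol | C=C1CC[C@H]2[C@@](C)(CO)CCC[C@]2(C)[C@H]1CC/C(C)=C/CO | intermediate
33 | labda-8(17),13E-diene-15,19-diyl diacetate | C=C1CC[C@H]2[C@@](C)(COC(C)=O)CCC[C@]2(C)[C@H]1CC/C(C)=C/COC(C)=O | intermediate
34 | 7α-hydroxylabda-8(17),13E-diene-15,19-diyl diacetate | C=C1[C@H](O)C[C@H]2[C@@](C)(COC(C)=O)CCC[C@]2(C)[C@H]1CC/C(C)=C/COC(C)=O | intermediate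
35 | 19-acetoxylabda-8(17),13E-diene-7α,15-diol, (4S,5R,7R,9R,10S) | C=C1[C@H](O)C[C@H]2[C@@](C)(COC(C)=O)CCC[C@]2(C)[C@H]1CC/C(C)=C/CO | target

Total step count: 27.
Longest linear sequence: 25 steps (steps 1–17 and 20–27). Steps 18 and 19 prepare the vinyl iodide.

Steps most likely to fail

1. Step 12. The cycloaddition may stall, because it joins a neopentyl diene terminus to a fully substituted β-carbon. Long exposure to the aluminium Lewis acid may then bring ionisation or β-elimination of the acetate, or leakage into the exo (cis-fused) mode.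
Fallback: keep the same two bonds but replace the acyloxy activator of the diene with a silyloxy group. This raises the diene HOMO and also removes the later diol differentiation. The fallback sets out from enal 15. TESOTf and Et3N (CH2Cl2, −78 to 0 °C) give the (1E,3E)-triethylsilyl dienol ether F1, which should close with Me2AlCl already at −78 °C to the 8β-triethylsilyloxy octalin imide F2. Hydrogenation over PtO2 gives the saturated silyloxy imide F3, and LiBH4 removes the auxiliary to leave the 8β-triethylsilyloxy C11 alcohol F4. Oxidation with DMP then returns to the route at aldehyde 21.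

2. Step 26. The ene oxidation may not distinguish cleanly between the exocyclic alkene and the C13 alkene, may attack the C9 methine, or may run on to the enone.
Fallback: introduce the C7 oxygen by enolate chemistry before the exocyclic alkene exists. The fallback sets out from ketone 30. KN(SiMe3)2 (THF, −78 °C) deprotonates the C7 methylene kinetically. 2-(Phenylsulfonyl)-3-phenyloxaziridine then hydroxylates the enolate by axial attack on the α face, away from C20, to give the 7α-hydroxy 8-ketone F5. Wittig methylenation with excess Ph3P=CH2 gives the 7α-hydroxy 8(17)-ene bis-silyl ether F6, and Bu4NF gives the 7α,15,19-triol F7. Acetyl chloride with 2,4,6-collidine at low temperature acetylates the two primary hydroxyls in preference to the axial secondary one. This returns to the route at 34.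

3. Step 27. Methanolysis may discriminate poorly between the two primary acetates, with partial loss of the C19 acetate.
Fallback: replace steric discrimination between two identical esters with two esters of different intrinsic lability. The fallback sets out from diol 32. Chloroacetic anhydride and pyridine at −20 °C acylate only the unhindered allylic hydroxyl to give the 15-chloroacetate F8. Ac2O with DMAP gives the 19-acetate 15-chloroacetate F9. SeO2 with t-BuOOH, with the C13 alkene still deactivated by an ester, gives the 7α-hydroxy 19-acetate 15-chloroacetate F10. Thiourea with NaHCO3 in EtOH removes the chloroacetate chemoselectively, which returns to the route at target 35.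

Further compounds
F1 | step 12 | (2E,7S,8E,10E)-11-(triethylsilyloxy)undeca-2,8,10-trienoyl oxazolidinone | CC[Si](CC)(CC)O/C=C/C=C/[C@@](C)(CO[Si](C)(C)C(C)(C)C)CCC/C(C)=C/C(=O)N1C(=O)OC[C@@H]1Cc1ccccc1
F2 | step 12 | trans-fused adduct, 6-ene, 8β-OTES, C11 imide, 19-OTBS | CC[Si](CC)(CC)O[C@H]1C=C[C@H]2[C@@](C)(CO[Si](C)(C)C(C)(C)C)CCC[C@]2(C)[C@H]1C(=O)N1C(=O)OC[C@@H]1Cc1ccccc1
F3 | step 12 | 6,7-dihydro derivative of F2 | CC[Si](CC)(CC)O[C@H]1CC[C@H]2[C@@](C)(CO[Si](C)(C)C(C)(C)C)CCC[C@]2(C)[C@H]1C(=O)N1C(=O)OC[C@@H]1Cc1ccccc1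
F4 | step 12 | 8β-triethylsilyloxy C11 alcohol, 19-OTBS | CC[Si](CC)(CC)O[C@H]1CC[C@H]2[C@@](C)(CO[Si](C)(C)C(C)(C)C)CCC[C@]2(C)[C@H]1CO
F5 | step 26 | 7α-hydroxy-17-norlabd-13E-en-8-one, 19-OTBS, 15-OTBDPS | O=C1[C@H](O)C[C@H]2[C@@](C)(CO[Si](C)(C)C(C)(C)C)CCC[C@]2(C)[C@H]1CC/C(C)=C/CO[Si](c1ccccc1)(c1ccccc1)C(C)(C)C
F6 | step 26 | labda-8(17),13E-dien-7α-ol, 19-OTBS, 15-OTBDPS | C=C1[C@H](O)C[C@H]2[C@@](C)(CO[Si](C)(C)C(C)(C)C)CCC[C@]2(C)[C@H]1CC/C(C)=C/CO[Si](c1ccccc1)(c1ccccc1)C(C)(C)C
F7 | step 26 | labda-8(17),13E-diene-7α,15,19-triol | C=C1[C@H](O)C[C@H]2[C@@](C)(CO)CCC[C@]2(C)[C@H]1CC/C(C)=C/CO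
F8 | step 27 | 19-hydroxylabda-8(17),13E-dien-15-yl chloroacetate | C=C1CC[C@H]2[C@@](C)(CO)CCC[C@]2(C)[C@H]1CC/C(C)=C/COC(=O)CCl
F9 | step 27 | 19-acetoxylabda-8(17),13E-dien-15-yl chloroacetate | C=C1CC[C@H]2[C@@](C)(COC(C)=O)CCC[C@]2(C)[C@H]1CC/C(C)=C/COC(=O)CCl
F10 | step 27 | 19-acetoxy-7α-hydroxylabda-8(17),13E-dien-15-yl chloroacetate | C=C1[C@H](O)C[C@H]2[C@@](C)(COC(C)=O)CCC[C@]2(C)[C@H]1CC/C(C)=C/COC(=O)CCl
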